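A direct plan would make the two isoflavones first and join them last: 8-chlorodaidzein A1 would be methylated at O7 only to the monomethyl ether A2, and genistein A3 would be permethylated to the trimethyl ether A4 and iodinated at C8 to the iodide A5.
A2 and A5 would then be joined by a copper-catalysed Ullmann etherification to the tetramethyl ether A6, and boron tribromide would free the four phenols of A6.
Its weakest steps would be:
- the Ullmann etherification of A2 with A5, which would have to make the C8–O bond of A6 at an electron-rich aryl iodide flanked by two ortho oxygen substituents, at the last and most costly stage, where slow coupling gives way to loss of iodine;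
- the iodination of A4, where C6 and C8 of the 5,7-dioxygenated ring are both activated and nothing in the substrate enforces C8;
- the mono-methylation of A1, which would rest only on the acidity gap between the 7- and 4'-hydroxyls, and with it the four methyl groups, three of them on A3, that are put on in separate steps only to come off again from A6.

**Retrosynthetic overview**
Key disconnection: both 3-arylchromenone units go back, by a 1,2-aryl shift in reverse (bonds C3–C1' and O1–C2 of each unit), to 2'-hydroxychalcones, so the target becomes one bis-chalcone whose para-phenylene ring is at once ring B of the chlorodaidzein unit and the O-substituent on C8 of the genistein unit.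
Ring A of the genistein unit bears oxygen on C5, C7, C8 and C8a, the pattern of 2,4,6-trimethoxyphenol 1: its hydroxyl becomes the ether oxygen on C8 by SNAr on 4-fluorobenzaldehyde 2, whose formyl group first activates the substitution and later becomes C2 of the chlorinated chromenone.
The resulting aldehyde 3 is acylated on its symmetric ring with the cinnamoyl chloride 4 and condensed with an acetophenone made from 2-chlororesorcinol, which completes the bis-chalcone.
Order of rings: diaryl ether first, then both pyranone rings together in the last skeletal step; no isoflavone exists before the ether, so ring-A halogenation, coupling at a hindered carbon and phenol differentiation by acidity do not arise.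

Key step: step 6

Remark: 1 and 4 are assumed to be bought as such; thallium salts are highly toxic, so step 6 is planned on a small scale with separate collection of the thallium waste.

Step 1
Reactants: 1 2,4,6-trimethoxyphenol; 2 4-fluorobenzaldehyde
Product: 3 4-(2,4,6-trimethoxyphenoxy)benzaldehyde
Conditions: K2CO3 (2 equiv), DMAc, 120 °C, Ar, 12 h
Reagents that add atoms: none
Why: Nucleophilic aromatic substitution (SNAr), in which the para-formyl group activates the C–F bond and the phenoxide of 1, although flanked by two methoxy groups, attacks an unhindered carbon, so the oxygen that will sit on C8 arrives with ring A and neither a ring-A halogenation nor a metal catalyst is needed; no stereocentre is formed.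

Step 2
Reactants: 3 4-(2,4,6-trimethoxyphenoxy)benzaldehyde; 4 (2E)-3-(4-methoxyphenyl)prop-2-enoyl chloride
Product: 6 4-{2-hydroxy-4,6-dimethoxy-3-[(2E)-3-(4-methoxyphenyl)prop-2-enoyl]phenoxy}benzaldehyde, via trimethoxy chalcone 5 (not isolated)
Conditions: 4 (1.15 equiv) and AlCl3 (3.5 equiv) premixed in CH2Cl2 at −20 °C, 3 added slowly, then rt, 6 h; ice, 1 M HCl
Reagents that add atoms: none
Why: Friedel–Crafts acylation followed in the same flask by chelation-directed ether cleavage: the two free positions of the trimethoxyphenyl ring are equivalent by symmetry and the formyl-bearing ring is deactivated, so a single ketone 5 should form, and AlCl3 held between the new carbonyl and the ortho-methoxy group wedged between acyl and aryloxy groups (twisted out of plane, hence the more basic and more strained one) should remove that methyl as CH3Cl while the other ortho-methoxy group stays; slow addition of 3 to the preformed acylating complex keeps acylation ahead of arene attack on the AlCl3-bound aldehyde, and the E alkene of 4 is carried through.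

Step 3
Reactants: 7 2-chlorobenzene-1,3-diol
Product: 8 1-(3-chloro-2,4-dihydroxyphenyl)ethan-1-one
Conditions: AcOH (1.2 equiv), BF3·OEt2 (solvent), 90 °C, 3 h; aq NaOAc
Reagents that add atoms: acetic acid, CC(=O)O
Why: BF3-promoted Friedel–Crafts acylation with the free acid, in which only C4 (equivalent to C6) of the symmetric diol is ortho to one hydroxyl and para to the other, and the product is held as a boron chelate that resists a second acylation; no stereocentre is formed.

Step 4
Reactants: 8 1-(3-chloro-2,4-dihydroxyphenyl)ethan-1-one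
Product: 9 1-[3-chloro-2-hydroxy-4-(methoxymethoxy)phenyl]ethan-1-one
Conditions: MOMCl (1.1 equiv), K2CO3 (1.5 equiv), acetone, 0 °C → rt, 4 h
Reagents that add atoms: chloromethyl methyl ether, COCCl
Why: Williamson-type O-alkylation differentiated by hydrogen bonding: the 2-hydroxyl is tied to the ketone oxygen and stays free for the later ring closure, while the more acidic 4-hydroxyl (para to the carbonyl, ortho to chlorine) is alkylated.

Step 5
Reactants: 6 4-{2-hydroxy-4,6-dimethoxy-3-[(2E)-3-(4-methoxyphenyl)prop-2-enoyl]phenoxy}benzaldehyde; 9 1-[3-chloro-2-hydroxy-4-(methoxymethoxy)phenyl]ethan-1-one (1.2 equiv)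
Product: 11 (2E)-1-[3-chloro-2-hydroxy-4-(methoxymethoxy)phenyl]-3-(4-{2-hydroxy-4,6-dimethoxy-3-[(2E)-3-(4-methoxyphenyl)prop-2-enoyl]phenoxy}phenyl)prop-2-en-1-one (bis-chalcone), via aldol adduct 10 (not isolated)
Conditions: KOH (50% aq, 12 equiv), EtOH, 0 °C → rt, 36 h, Ar; then cold dilute AcOH to pH 5
Reagents that add atoms: none
Why: Claisen–Schmidt condensation (crossed aldol, then E1cB loss of water): 6 has no enolisable C–H and one aldehyde, so 9 is the only enolate donor and the formyl group the only fast acceptor, the chalcone already present is a poor Michael acceptor as its phenoxide, and dehydration of the racemic aldol 10 gives the conjugated E alkene under thermodynamic control.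

Step 6
Reactants: 11 bis-chalcone
Product: 13 8-chloro-3-(4-{[5,7-dimethoxy-3-(4-methoxyphenyl)-4-oxo-4H-chromen-8-yl]oxy}phenyl)-7-hydroxy-4H-chromen-4-one, via bis(dimethyl acetal) 12 (not isolated)
Conditions: Tl(NO3)3·3H2O (2.5 equiv), MeOH–HC(OMe)3 (3:1), rt, dark, 20 h; TlNO3 filtered off; then 10% aq HCl, MeOH, 60 °C, 4 h
Reagents that add atoms: none
Why: Oxidative 1,2-aryl migration of 2'-hydroxychalcones with trivalent thallium, run on both enones at once: methanol adds to the benzylic β-carbon of each enone while thallium binds the α-carbon, and departure of monovalent thallium pulls the β-aryl group across through a phenonium ion, leaving an oxocarbenium ion at the old β-carbon that methanol traps as the dimethyl acetal 12. The closest known reaction is the Tl(NO3)3 rearrangement of single 2'-hydroxy-4-alkoxychalcones to isoflavones; both migrating rings carry the para oxygen donor it needs (methoxy on ring B of the genistein unit, aryloxy on the linker ring), which should favour migration over aurone formation. In the acid stage each pyranone ring closes 6-exo-trig by attack of the 2'-hydroxyl on the oxocarbenium ion released from the acetal, loss of methanol gives the 4H-chromen-4-one, and the same acid removes the methoxymethyl group. The only selectivity needed is which ortho oxygen of the genistein ring A closes the ring, and the substrate settles it because the other ortho oxygen is still a methyl ether, so the linker oxygen must end on C8. The two α-stereocentres of 12 form without control and vanish when C3 becomes sp2, so no stereocentre remains. In one operation the step should make both C3–aryl bonds and both O1–C2 bonds, that is both isoflavone skeletons, from a precursor put together by one substitution, one acylation and one aldol condensation.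

Step 7
Reactants: 13 8-chloro-3-(4-{[5,7-dimethoxy-3-(4-methoxyphenyl)-4-oxo-4H-chromen-8-yl]oxy}phenyl)-7-hydroxy-4H-chromen-4-one
Product: 15 bisoflavolin H, via tetrakis(dibromoboryl) ether 14 (not isolated)
Conditions: BBr3 (10 equiv), CH2Cl2, −78 °C → rt, 16 h; then ice-water
Reagents that add atoms: none
Why: Lewis-acid cleavage of aryl methyl ethers, in which bromide attacks only the methyl carbons of the boron-bound ethers (the chelated 5-methoxy group first), so the diaryl ether, the aryl chloride and both pyranones should survive, and the cold aprotic medium avoids the acid-induced ring opening and reclosure (Wessely–Moser type) that could move the ether from C8 to C6; water then frees the phenols and no stereocentre is present.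

## Compound list
1 | 2,4,6-trimethoxyphenol | Oc1c(OC)cc(OC)cc1OC | starting material
2 | 4-fluorobenzaldehyde | O=Cc1ccc(F)cc1 | starting material
3 | 4-(2,4,6-trimethoxyphenoxy)benzaldehyde | O=Cc1ccc(Oc2c(OC)cc(OC)cc2OC)cc1 | intermediate
4 | (2E)-3-(4-methoxyphenyl)prop-2-enoyl chloride | COc1ccc(/C=C/C(=O)Cl)cc1 | starting material
5 | 4-{2,4,6-trimethoxy-3-[(2E)-3-(4-methoxyphenyl)prop-2-enoyl]phenoxy}benzaldehyde | COc1ccc(/C=C/C(=O)c2c(OC)cc(OC)c(Oc3ccc(C=O)cc3)c2OC)cc1 | intermediate
6 | 4-{2-hydroxy-4,6-dimethoxy-3-[(2E)-3-(4-methoxyphenyl)prop-2-enoyl]phenoxy}benzaldehyde | COc1ccc(/C=C/C(=O)c2c(OC)cc(OC)c(Oc3ccc(C=O)cc3)c2O)cc1 | intermediate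
7 | 2-chlorobenzene-1,3-diol (2-chlororesorcinol) | Oc1cccc(O)c1Cl | starting material
8 | 1-(3-chloro-2,4-dihydroxyphenyl)ethan-1-one | CC(=O)c1ccc(O)c(Cl)c1O | intermediate
9 | 1-[3-chloro-2-hydroxy-4-(methoxymethoxy)phenyl]ethan-1-one | CC(=O)c1ccc(OCOC)c(Cl)c1O | intermediate
10 | 1-[3-chloro-2-hydroxy-4-(methoxymethoxy)phenyl]-3-hydroxy-3-(4-{2-hydroxy-4,6-dimethoxy-3-[(2E)-3-(4-methoxyphenyl)prop-2-enoyl]phenoxy}phenyl)propan-1-one, racemic | COCOc1ccc(C(=O)CC(O)c2ccc(Oc3c(OC)cc(OC)c(C(=O)/C=C/c4ccc(OC)cc4)c3O)cc2)c(O)c1Cl | intermediate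
11 | (2E)-1-[3-chloro-2-hydroxy-4-(methoxymethoxy)phenyl]-3-(4-{2-hydroxy-4,6-dimethoxy-3-[(2E)-3-(4-methoxyphenyl)prop-2-enoyl]phenoxy}phenyl)prop-2-en-1-one | COCOc1ccc(C(=O)/C=C/c2ccc(Oc3c(OC)cc(OC)c(C(=O)/C=C/c4ccc(OC)cc4)c3O)cc2)c(O)c1Cl | intermediate
12 | 1-[3-chloro-2-hydroxy-4-(methoxymethoxy)phenyl]-2-(4-{3-[3,3-dimethoxy-2-(4-methoxyphenyl)propanoyl]-2-hydroxy-4,6-dimethoxyphenoxy}phenyl)-3,3-dimethoxypropan-1-one, mixture of stereoisomers | COCOc1ccc(C(=O)C(C(OC)OC)c2ccc(Oc3c(OC)cc(OC)c(C(=O)C(C(OC)OC)c4ccc(OC)cc4)c3O)cc2)c(O)c1Cl | intermediate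
13 | 8-chloro-3-(4-{[5,7-dimethoxy-3-(4-methoxyphenyl)-4-oxo-4H-chromen-8-yl]oxy}phenyl)-7-hydroxy-4H-chromen-4-one | O=c1c(-c2ccc(Oc3c(OC)cc(OC)c4c(=O)c(-c5ccc(OC)cc5)coc34)cc2)coc2c(Cl)c(O)ccc12 | intermediate
14 | tetrakis(dibromoboryl) ether of 15, drawn in its simplest form with each phenol oxygen carrying BBr2 | O=c1c(-c2ccc(Oc3c(OB(Br)Br)cc(OB(Br)Br)c4c(=O)c(-c5ccc(OB(Br)Br)cc5)coc34)cc2)coc2c(Cl)c(OB(Br)Br)ccc12 | intermediate
15 | bisoflavolin H, 8-chloro-3-(4-{[5,7-dihydroxy-3-(4-hydroxyphenyl)-4-oxo-4H-chromen-8-yl]oxy}phenyl)-7-hydroxy-4H-chromen-4-one | O=c1c(-c2ccc(Oc3c(O)cc(O)c4c(=O)c(-c5ccc(O)cc5)coc34)cc2)coc2c(Cl)c(O)ccc12 | target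

Total step count: 7. Longest linear sequence: 5 steps (steps 1, 2, 5, 6, 7).

Steps most likely to fail:

1. Step 6. The aryl shift in the chlorinated half may be slow, because an aryloxy group is a weaker donor than methoxy. Oxidative closure to an aurone, acid-induced closure of the ring-A chalcone to a flavanone that no longer rearranges, or early loss of the methoxymethyl group could then compete. Fallback: starting from 11, both chalcones would first be closed on purpose (NaOAc, EtOH, reflux) to the bis-flavanone F1. The aryl shift would then be run on the flavanones with PhI(OAc)2 and TsOH in HC(OMe)3 (enol ether formation, attack of trivalent iodine at C3, migration of the C2 aryl group to C3, loss of PhI), which should give the methoxymethyl-protected bis-isoflavone F2. Warming F2 with HCl in MeOH would remove the methoxymethyl group and bring the route back at 13.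

2. Step 2. The Lewis acid may turn the free aldehyde or the new enone into an electrophile for a second electron-rich ring, leading to arene addition and oligomer formation, or it may cleave the second ortho-methyl group as well. Fallback: starting from 3, the aldehyde would be masked as the dioxolane F3 (ethane-1,2-diol, TsOH, toluene, water removed). F3 would be lithiated between two methoxy groups (n-BuLi, TMEDA, THF, 0 °C; the two such positions are equivalent) to the aryllithium F4. F4 would be acylated with the N-methoxy-N-methylamide F5 (from 4 and MeNHOMe·HCl, pyridine) and the mixture quenched with aqueous NH4Cl to give the acetal-protected trimethoxy chalcone F6. BCl3 (CH2Cl2, −78 → −20 °C) would then remove the crowded ortho-methyl group of F6 through the boron chelate, and aqueous acid in the work-up would release the aldehyde, which brings the route back at 6. In this variant the ring reacts as an organolithium nucleophile and no acylating Lewis acid meets a free aldehyde.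

3. Step 5. Strong base may cause retro-aldol cleavage of the chalcone already present, Michael addition of the ketone enolate to an enone, or disproportionation of the aldehyde, while the phenoxide ketone enolises slowly. Fallback: starting from 9, double deprotonation with LiN(SiMe3)2 (2.1 equiv, THF, −78 °C) would give the dilithium enolate phenoxide F7. CBr4 would brominate F7 at carbon, and a cold quench with AcOH, before the phenoxide can close onto the new C–Br bond, would give the bromoketone F8. PPh3 (toluene, rt) would give the phosphonium bromide F9 and aqueous Na2CO3 the stabilised ylide F10. F10 and 6 in toluene at 90 °C would form the E enone by Wittig olefination without base and bring the route back at 11.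

Further compounds
F1 | step 6 | 8-chloro-2-(4-{[5,7-dimethoxy-2-(4-methoxyphenyl)-4-oxo-3,4-dihydro-2H-chromen-8-yl]oxy}phenyl)-7-(methoxymethoxy)-2,3-dihydro-4H-chromen-4-one, mixture of stereoisomers | O=C1CC(c2ccc(Oc3c(OC)cc(OC)c4C(=O)CC(c5ccc(OC)cc5)Oc34)cc2)Oc2c(Cl)c(OCOC)ccc12
F2 | step 6 | 8-chloro-3-(4-{[5,7-dimethoxy-3-(4-methoxyphenyl)-4-oxo-4H-chromen-8-yl]oxy}phenyl)-7-(methoxymethoxy)-4H-chromen-4-one | O=c1c(-c2ccc(Oc3c(OC)cc(OC)c4c(=O)c(-c5ccc(OC)cc5)coc34)cc2)coc2c(Cl)c(OCOC)ccc12
F3 | step 2 | 2-[4-(2,4,6-trimethoxyphenoxy)phenyl]-1,3-dioxolane | COc1cc(OC)c(Oc2ccc(C3OCCO3)cc2)c(OC)c1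
F4 | step 2 | {3-[4-(1,3-dioxolan-2-yl)phenoxy]-2,4,6-trimethoxyphenyl}lithium | [Li]c1c(OC)cc(OC)c(Oc2ccc(C3OCCO3)cc2)c1OC
F5 | step 2 | (2E)-N-methoxy-N-methyl-3-(4-methoxyphenyl)prop-2-enamide | COc1ccc(/C=C/C(=O)N(C)OC)cc1
F6 | step 2 | (2E)-1-{3-[4-(1,3-dioxolan-2-yl)phenoxy]-2,4,6-trimethoxyphenyl}-3-(4-methoxyphenyl)prop-2-en-1-one | COc1ccc(/C=C/C(=O)c2c(OC)cc(OC)c(Oc3ccc(C4OCCO4)cc3)c2OC)cc1
F7 | step 5 | dilithium 2-chloro-3-(methoxymethoxy)-6-(1-oxidoethenyl)phenolate, drawn with O–Li bonds | C=C(O[Li])c1ccc(OCOC)c(Cl)c1O[Li]
F8 | step 5 | 2-bromo-1-[3-chloro-2-hydroxy-4-(methoxymethoxy)phenyl]ethan-1-one | COCOc1ccc(C(=O)CBr)c(O)c1Cl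
F9 | step 5 | {2-[3-chloro-2-hydroxy-4-(methoxymethoxy)phenyl]-2-oxoethyl}(triphenyl)phosphonium bromide | [Br-].COCOc1ccc(C(=O)C[P+](c2ccccc2)(c2ccccc2)c2ccccc2)c(O)c1Cl
F10 | step 5 | 1-[3-chloro-2-hydroxy-4-(methoxymethoxy)phenyl]-2-(triphenylphosphoranylidene)ethan-1-one | COCOc1ccc(C(=O)C=P(c2ccccc2)(c2ccccc2)c2ccccc2)c(O)c1Cl
A1 | direct plan | 8-chloro-7-hydroxy-3-(4-hydroxyphenyl)-4H-chromen-4-one (8-chlorodaidzein) | O=c1c(-c2ccc(O)cc2)coc2c(Cl)c(O)ccc12
A2 | direct plan | 8-chloro-3-(4-hydroxyphenyl)-7-methoxy-4H-chromen-4-one | O=c1c(-c2ccc(O)cc2)coc2c(Cl)c(OC)ccc12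
A3 | direct plan | genistein, 5,7-dihydroxy-3-(4-hydroxyphenyl)-4H-chromen-4-one | O=c1c(-c2ccc(O)cc2)coc2cc(O)cc(O)c12
A4 | direct plan | 5,7-dimethoxy-3-(4-methoxyphenyl)-4H-chromen-4-one | O=c1c(-c2ccc(OC)cc2)coc2cc(OC)cc(OC)c12
A5 | direct plan | 8-iodo-5,7-dimethoxy-3-(4-methoxyphenyl)-4H-chromen-4-one | O=c1c(-c2ccc(OC)cc2)coc2c(I)c(OC)cc(OC)c12
A6 | direct plan | 8-chloro-3-(4-{[5,7-dimethoxy-3-(4-methoxyphenyl)-4-oxo-4H-chromen-8-yl]oxy}phenyl)-7-methoxy-4H-chromen-4-one | O=c1c(-c2ccc(Oc3c(OC)cc(OC)c4c(=O)c(-c5ccc(OC)cc5)coc34)cc2)coc2c(Cl)c(OC)ccc12
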